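**Retrosynthetic overview**
1. Bonnaniol is (2R,3R)-6-geranylaromadendrin. The last operation only removes three MOM groups and one silyl group.
2. Key disconnection: the C2–C3 bond of the pyranone ring. Putting the 3-oxygen back between C2 and C3 gives a racemic seven-membered 2-aryl-1,3-benzodioxepine, the cyclic acetal of a 4-oxygenated benzaldehyde with an o-hydroxyphenacyl alcohol, used as its enol silane. It contracts 7→6 under a chiral counter-anion by expelling that oxygen from the ring.
3. Enabling feature: in the pyranone ring, C2 lies between ring oxygen O1 and the para-oxygenated B-ring, so it ionises to a doubly stabilised oxocarbenium ion. C3 carries oxygen next to the C4 ketone, so it is an enediol carbon. O1–C2/C3(O)–C4=O is therefore a latent intramolecular aldol whose partners can be tied together through the 3-oxygen.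
4. The 6-geranyl pattern is fixed by symmetry. 4-Geranyl-3,5-bis(methoxymethoxy)phenol (ortho-metalation/geranylation of resorcinol bis-MOM ether, then C–H borylation/oxidation) has two equivalent ortho positions, one of which is acylated.
5. Ring order: the A- and B-rings are bought, the seven-membered acetal ring is closed in step 11, and the pyranone ring is made from it in step 13.

Key step: step 13

Assumption: the SMILES encodes (2R,3R), 2,3-trans, with an (E)-geranyl group at C6 (geranyl = (2E)-3,7-dimethylocta-2,6-dien-1-yl). The sense of induction of the catalyst in step 13 cannot be derived from precedent. Both antipodes are accessible from (R)- or (S)-BINOL, and the one that leads to the (2R) series is meant.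

**Step 1**
Reactants: 1 resorcinol
Product: 2 1,3-bis(methoxymethoxy)benzene
Conditions: NaH (2.2 equiv), MOMCl (2.2 equiv), DMF, 0 °C → rt
Reagents that add atoms: chloromethyl methyl ether, COCCl
Why: Williamson-type O-alkylation of the bis-phenoxide installs two MOM groups, which later direct the metalations and fall together in the last step.

**Step 2**
Reactants: 2 1,3-bis(methoxymethoxy)benzene; 3 geranyl bromide
Product: 5 2-geranyl-1,3-bis(methoxymethoxy)benzene, via 2-lithio-1,3-bis(methoxymethoxy)benzene 4 (not isolated)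
Conditions: n-BuLi (1.1 equiv), THF, 0 °C; CuI (10 mol %), then 3, −78 °C → rt
Reagents that add atoms: none
Why: Directed ortho-metalation removes the C–H between the two coordinating OMOM groups, and copper-assisted SN2 allylation at the primary allylic bromide keeps the E geometry of the chain.

**Step 3**
Reactants: 5 2-geranyl-1,3-bis(methoxymethoxy)benzene
Product: 7 4-geranyl-3,5-bis(methoxymethoxy)phenol, via arylboronic pinacol ester 6 (not isolated)
Conditions: [Ir(OMe)(cod)]2 (1.5 mol %), dtbpy (3 mol %), B2pin2 (1.0 equiv), THF, 60 °C; then aq NaOH, H2O2, 0 °C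
Reagents that add atoms: hydrogen peroxide, OO
Why: Sterically governed iridium-catalysed aromatic C–H borylation takes the only ring C–H without an ortho substituent, and nucleophilic peroxide oxidises the C–B bond to the symmetric phenol without touching the isolated trisubstituted alkenes.

**Step 4**
Reactants: 7 4-geranyl-3,5-bis(methoxymethoxy)phenol
Product: 8 5-(1-ethoxyethoxy)-2-geranyl-1,3-bis(methoxymethoxy)benzene (racemic at the acetal carbon)
Conditions: ethyl vinyl ether (5 equiv), PPTS (5 mol %), CH2Cl2, rt
Reagents that add atoms: ethyl vinyl ether, C=COCC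
Why: Acid-catalysed addition of the phenol to the enol ether gives an ethoxyethyl (EE) acetal that coordinates lithium like a MOM group but is far more acid-labile, and its stereocentre is irrelevant because it is removed in step 8.

**Step 5**
Reactants: 9 methyl glycolate
Product: 10 methyl 2-(1-ethoxyethoxy)acetate (racemic)
Conditions: ethyl vinyl ether (2 equiv), PPTS (2 mol %), CH2Cl2, 0 °C → rt
Reagents that add atoms: ethyl vinyl ether, C=COCC
Why: The same acid-catalysed enol ether addition masks the primary alcohol with the group already used on the phenol, so that both fall in one later operation.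

**Step 6**
Reactants: 10 methyl 2-(1-ethoxyethoxy)acetate
Product: 11 2-(1-ethoxyethoxy)-N-methoxy-N-methylacetamide
Conditions: MeNH(OMe)·HCl (1.5 equiv), i-PrMgCl (3.0 equiv), THF, −20 °C
Reagents that add atoms: N,O-dimethylhydroxylamine hydrochloride, CNOC.Cl
Why: Aminolysis of the ester by the magnesium amide made in the flask (Weinreb amide synthesis) is fast at low temperature and leaves the base-stable EE acetal intact.

**Step 7**
Reactants: 8 5-(1-ethoxyethoxy)-2-geranyl-1,3-bis(methoxymethoxy)benzene; 11 2-(1-ethoxyethoxy)-N-methoxy-N-methylacetamide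
Product: 14 2-(1-ethoxyethoxy)-1-[6-(1-ethoxyethoxy)-3-geranyl-2,4-bis(methoxymethoxy)phenyl]ethan-1-one, via aryllithium 12 (not isolated), via tetrahedral lithium adduct 13 (not isolated)
Conditions: n-BuLi (1.1 equiv), THF, 0 °C; 11, −78 → 0 °C; then H2O
Reagents that add atoms: none
Why: Directed ortho-metalation can give only one aryllithium because the two remaining ring C–H bonds are equivalent and each lies between OEE and OMOM, and the chelated Weinreb adduct stops the acylation at the ketone (Weinreb ketone synthesis).

**Step 8**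
Reactants: 14 2-(1-ethoxyethoxy)-1-[6-(1-ethoxyethoxy)-3-geranyl-2,4-bis(methoxymethoxy)phenyl]ethan-1-one
Product: 15 1-[3-geranyl-6-hydroxy-2,4-bis(methoxymethoxy)phenyl]-2-hydroxyethan-1-one
Conditions: PPTS (10 mol %), MeOH, rt
Reagents that add atoms: none
Why: Mild acid-catalysed acetal exchange with methanol cleaves the two acetaldehyde-derived EE acetals much faster than the formaldehyde-derived MOM ethers and does not protonate the geranyl alkenes.

**Step 9**
Reactants: 16 4-hydroxybenzaldehyde
Product: 17 4-(methoxymethoxy)benzaldehyde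
Conditions: NaH (1.1 equiv), MOMCl (1.1 equiv), DMF, 0 °C
Reagents that add atoms: chloromethyl methyl ether, COCCl
Why: O-Alkylation of the phenoxide gives the B-ring the same protecting group as the A-ring while keeping the para-oxygen a strong donor.

**Step 10**
Reactants: 17 4-(methoxymethoxy)benzaldehyde
Product: 18 1-(dimethoxymethyl)-4-(methoxymethoxy)benzene
Conditions: HC(OMe)3 (1.5 equiv), PPTS (2 mol %), MeOH, rt
Reagents that add atoms: trimethyl orthoformate, COC(OC)OC
Why: Orthoformate-driven acetalisation of an electron-rich aromatic aldehyde proceeds under acid too weak to exchange the aryl MOM ether.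

**Step 11**
Reactants: 15 1-[3-geranyl-6-hydroxy-2,4-bis(methoxymethoxy)phenyl]-2-hydroxyethan-1-one; 18 1-(dimethoxymethyl)-4-(methoxymethoxy)benzene
Product: 19 rac-7-geranyl-6,8-bis(methoxymethoxy)-2-[4-(methoxymethoxy)phenyl]-4H-1,3-benzodioxepin-5-one
Conditions: PPTS (10 mol %), toluene, 5 Å MS, 70 °C; chromatography on Et3N-deactivated silica
Reagents that add atoms: none
Why: Acid-catalysed transacetalisation of a diol whose two oxygens are held 1,4 across the aromatic C=C closes the only possible ring (phenol onto the oxocarbenium ion, 7-endo-trig), is driven by uptake of methanol, and gives a racemic acetal centre that does not matter.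

**Step 12**
Reactants: 19 rac-7-geranyl-6,8-bis(methoxymethoxy)-2-[4-(methoxymethoxy)phenyl]-4H-1,3-benzodioxepin-5-one
Product: 21 rac-7-geranyl-6,8-bis(methoxymethoxy)-2-[4-(methoxymethoxy)phenyl]-5-(triethylsilyloxy)-2H-1,3-benzodioxepine, via potassium enolate 20 (not isolated)
Conditions: KHMDS (1.1 equiv), THF, −78 °C; TESCl (1.2 equiv), −78 → −40 °C; pH 7 buffer
Reagents that add atoms: chlorotriethylsilane, CC[Si](Cl)(CC)CC
Why: Kinetic deprotonation at the only enolisable position (the ring CH2) and O-silylation of the potassium enolate give the cyclic enol silane in the absence of any acid, so the acetal stays closed.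

**Step 13**
Reactants: 21 rac-7-geranyl-6,8-bis(methoxymethoxy)-2-[4-(methoxymethoxy)phenyl]-5-(triethylsilyloxy)-2H-1,3-benzodioxepine
Product: 23 (2R,3R)-6-geranyl-5,7-bis(methoxymethoxy)-2-[4-(methoxymethoxy)phenyl]-3-(triethylsilyloxy)chroman-4-one, via ring-opened oxocarbenium ion 22 (not isolated)
Conditions: chiral BINOL-derived imidodiphosphorimidate (IDPi, 3,3′-aryl, N-triflyl; 5 mol %), toluene (0.02 M), −60 °C; Et3N quench
Reagents that add atoms: none
Why: Proposed new method: the acid is silylated in the flask by a trace of 21, the silylium–IDPi pair silylates the enol-ether oxygen O3 of the acetal, the C2–O3 bond ionises under the push of ring oxygen O1 and of the para-oxygenated B-ring, the tethered 1,2-bis(silyloxy)alkene of 22 attacks C2 through C4 (the later C3), and the silyloxocarbenium ion at C5 (the later C4) returns Et3Si+ to the anion, so that 21 isomerises to 23 and O3 leaves the ring as the 3-oxygen (seven- to six-membered ring contraction). The closest known reaction types are the Petasis–Ferrier rearrangement, the acid-catalysed ring contraction of 4,5-dihydro-1,3-dioxepines (cyclic vinyl acetals) to tetrahydrofuran-3-carbaldehydes including its chiral phosphoric acid version on racemic acetals, and the silylium-IDPi Mukaiyama addition of enol silanes to acetal-derived oxocarbenium ions; what is new is the extra silyloxy group on the alkene, which moves the nucleophilic site to the oxygen-bearing carbon and turns a loss of two ring atoms into a loss of one. The pyranone ring closes in a 6-endo-trig, enol-endo Mukaiyama aldol mode, which is allowed for six-membered rings. C2 is controlled by the confined chiral anion, which shields one face of the planar E-oxocarbenium ion, and since the acetal centre is erased on ionisation and unreacted 21 racemises by reversible ring opening, both enantiomers of 21 are funnelled into the (2R) series; C3 follows from C2 because the E-oxocarbenium ion and the ring-derived alkene geometry (O3 cis to the aryl group) lead to the 2,3-trans diequatorial half-chair, which is also the thermodynamic epimer at the enolisable C3. Regioselectivity for C4 over C5 is secured because attack through C4 leaves a cation stabilised by silyloxy and the electron-rich aryl group, whereas attack through C5 would build a quaternary centre and a less stabilised cation in a five-membered ring. Chemoselectivity is secured because only the benzylidene-type acetal gives a doubly stabilised cation at this temperature, while the MOM acetals and the geranyl alkenes (para to O1, out of reach of C2) should stay untouched at high dilution.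

**Step 14**
Reactants: 23 (2R,3R)-6-geranyl-5,7-bis(methoxymethoxy)-2-[4-(methoxymethoxy)phenyl]-3-(triethylsilyloxy)chroman-4-one
Product: 24 bonnaniol
Conditions: 3 M aq HCl–MeOH (1:5), 45 °C, argon
Reagents that add atoms: none
Why: Acid-catalysed methanolysis of the three MOM acetals and the TES ether is the usual unmasking of geranylated flavonoids, breaks no bond at C2 or C3, and meets the thermodynamically preferred 2,3-trans isomer, so the configuration from step 13 is kept.

**Compound list**
1 | resorcinol | Oc1cccc(O)c1 | starting material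
2 | 1,3-bis(methoxymethoxy)benzene | COCOc1cccc(OCOC)c1 | intermediate
3 | geranyl bromide | CC(C)=CCC/C(C)=C/CBr | starting material
4 | 2-lithio-1,3-bis(methoxymethoxy)benzene (not isolated) | [Li]c1c(OCOC)cccc1OCOC | intermediate
5 | 2-geranyl-1,3-bis(methoxymethoxy)benzene | CC(C)=CCC/C(C)=C/Cc1c(OCOC)cccc1OCOC | intermediate
6 | 2-[4-geranyl-3,5-bis(methoxymethoxy)phenyl]-4,4,5,5-tetramethyl-1,3,2-dioxaborolane (not isolated) | CC(C)=CCC/C(C)=C/Cc1c(OCOC)cc(B2OC(C)(C)C(C)(C)O2)cc1OCOC | intermediate
7 | 4-geranyl-3,5-bis(methoxymethoxy)phenol | CC(C)=CCC/C(C)=C/Cc1c(OCOC)cc(O)cc1OCOC | intermediate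
8 | 5-(1-ethoxyethoxy)-2-geranyl-1,3-bis(methoxymethoxy)benzene (racemic) | CC(C)=CCC/C(C)=C/Cc1c(OCOC)cc(OC(C)OCC)cc1OCOC | intermediate
9 | methyl glycolate | COC(=O)CO | starting material
10 | methyl 2-(1-ethoxyethoxy)acetate (racemic) | CCOC(C)OCC(=O)OC | intermediate
11 | 2-(1-ethoxyethoxy)-N-methoxy-N-methylacetamide (racemic) | CCOC(C)OCC(=O)N(C)OC | intermediate
12 | 2-(1-ethoxyethoxy)-5-geranyl-4,6-bis(methoxymethoxy)phenyllithium (not isolated) | CC(C)=CCC/C(C)=C/Cc1c(OCOC)cc(OC(C)OCC)c([Li])c1OCOC | intermediate
13 | lithium alkoxide adduct of 12 to the carbonyl group of 11 (not isolated) | CC(C)=CCC/C(C)=C/Cc1c(OCOC)cc(OC(C)OCC)c(C(O[Li])(COC(C)OCC)N(C)OC)c1OCOC | intermediate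
14 | 2-(1-ethoxyethoxy)-1-[6-(1-ethoxyethoxy)-3-geranyl-2,4-bis(methoxymethoxy)phenyl]ethan-1-one (mixture at the two EE centres) | CC(C)=CCC/C(C)=C/Cc1c(OCOC)cc(OC(C)OCC)c(C(=O)COC(C)OCC)c1OCOC | intermediate
15 | 1-[3-geranyl-6-hydroxy-2,4-bis(methoxymethoxy)phenyl]-2-hydroxyethan-1-one | CC(C)=CCC/C(C)=C/Cc1c(OCOC)cc(O)c(C(=O)CO)c1OCOC | intermediate
16 | 4-hydroxybenzaldehyde | O=Cc1ccc(O)cc1 | starting material
17 | 4-(methoxymethoxy)benzaldehyde | COCOc1ccc(C=O)cc1 | intermediate
18 | 1-(dimethoxymethyl)-4-(methoxymethoxy)benzene | COCOc1ccc(C(OC)OC)cc1 | intermediate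
19 | rac-7-geranyl-6,8-bis(methoxymethoxy)-2-[4-(methoxymethoxy)phenyl]-4H-1,3-benzodioxepin-5-one | CC(C)=CCC/C(C)=C/Cc1c(OCOC)cc2OC(c3ccc(OCOC)cc3)OCC(=O)c2c1OCOC | intermediate
20 | potassium enolate of 19 (not isolated) | CC(C)=CCC/C(C)=C/Cc1c(OCOC)cc2OC(c3ccc(OCOC)cc3)OC=C(O[K])c2c1OCOC | intermediate
21 | rac-7-geranyl-6,8-bis(methoxymethoxy)-2-[4-(methoxymethoxy)phenyl]-5-(triethylsilyloxy)-2H-1,3-benzodioxepine | CC(C)=CCC/C(C)=C/Cc1c(OCOC)cc2OC(c3ccc(OCOC)cc3)OC=C(O[Si](CC)(CC)CC)c2c1OCOC | intermediate
22 | ring-opened E-aryloxocarbenium ion bearing the 1,2-bis(triethylsilyloxy)alkene; cation of the ion pair with the IDPi anion, its second Et3Si group is carried by the catalyst cycle (not isolated) | CC(C)=CCC/C(C)=C/Cc1c(OCOC)cc(/[O+]=C/c2ccc(OCOC)cc2)c(/C(O[Si](CC)(CC)CC)=C\O[Si](CC)(CC)CC)c1OCOC | intermediate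
23 | (2R,3R)-6-geranyl-5,7-bis(methoxymethoxy)-2-[4-(methoxymethoxy)phenyl]-3-(triethylsilyloxy)chroman-4-one | CC(C)=CCC/C(C)=C/Cc1c(OCOC)cc2c(c1OCOC)C(=O)[C@H](O[Si](CC)(CC)CC)[C@@H](c1ccc(OCOC)cc1)O2 | intermediate
24 | bonnaniol, (2R,3R)-6-geranyl-3,5,7-trihydroxy-2-(4-hydroxyphenyl)chroman-4-one | CC(C)=CCC/C(C)=C/Cc1c(O)cc2c(c1O)C(=O)[C@H](O)[C@@H](c1ccc(O)cc1)O2 | target

**Step count and risks**

Total step count: 14. Longest linear sequence: 10 steps (1, 2, 3, 4, 7, 8, 11, 12, 13, 14).

Steps most likely to fail:

1. **Step 13.**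
   - What may go wrong: weak facial discrimination within the ion pair, closure through the aryl-bearing enol carbon to a five-membered ring, or silylium attack on the MOM acetals.
   - The fallback uses known chemistry, sets out from 8 and returns to the route at 24.
   - 8 is lithiated as in step 7 (12) and acylated with N-methoxy-N-methylacetamide to 1-[6-(1-ethoxyethoxy)-3-geranyl-2,4-bis(methoxymethoxy)phenyl]ethan-1-one F1.
   - Claisen–Schmidt condensation with 17 (KOH, EtOH) gives the (E)-chalcone F2.
   - Juliá–Colonna epoxidation (poly-L-leucine, urea–H2O2, DBU, THF) is a nucleophilic epoxidation that ignores the geranyl alkenes. It gives the (αR,βS)-epoxychalcone F3.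
   - AcOH–THF–H2O frees the 2′-hydroxy epoxychalcone F4. Its phenol opens the epoxide at the benzylic carbon with inversion (6-endo, catalytic CSA, CH2Cl2) to the (2R,3R)-tri-MOM flavanonol F5.
   - The conditions of step 14 convert F5 into 24.

2. **Step 11.**
   - What may go wrong: an unfavourable equilibrium, because the chelated phenol is a weak nucleophile and a good leaving group, hydrolysis during isolation, or premature uncatalysed rearrangement.
   - The fallback replaces the equilibrium acetalisation by an irreversible oxidative ring closure. It sets out from 8 and 17 and returns at 19.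
   - 17 is reduced (NaBH4, MeOH) to 4-(methoxymethoxy)benzyl alcohol F6.
   - F6 is alkylated with 2-chloro-N-methoxy-N-methylacetamide (NaH, THF) to the Weinreb amide F7.
   - Aryllithium 12 made from 8 adds to F7 to give the benzyloxymethyl ketone F8.
   - PPTS in MeOH frees the phenol F9.
   - DDQ (CH2Cl2, 4 Å MS, 0 °C) abstracts hydride from the para-oxygenated benzyl ether, and the neighbouring phenol traps the oxocarbenium ion to give 19.

3. **Step 3.**
   - What may go wrong: hydroboration or isomerisation of the geranyl alkenes by iridium hydride and pinacolborane, or stalled conversion.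
   - The fallback moves the C–H borylation ahead of the chain. It sets out from 2 and returns at 7.
   - 2 is borylated under the same catalyst at its only unhindered position to the boronate F10, which is oxidised (H2O2, NaOH) to 3,5-bis(methoxymethoxy)phenol F11.
   - TIPSCl and imidazole give the silyl ether F12. Its bulky group blocks both neighbouring positions, so n-BuLi lithiates only between the two OMOM groups.
   - Alkylation with 3 gives the geranylated silyl ether F13, and TBAF (THF, 0 °C) releases 7.

**Further compounds**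
F1 | step 13 | 1-[6-(1-ethoxyethoxy)-3-geranyl-2,4-bis(methoxymethoxy)phenyl]ethan-1-one | CC(C)=CCC/C(C)=C/Cc1c(OCOC)cc(OC(C)OCC)c(C(C)=O)c1OCOC
F2 | step 13 | (E)-1-[6-(1-ethoxyethoxy)-3-geranyl-2,4-bis(methoxymethoxy)phenyl]-3-[4-(methoxymethoxy)phenyl]prop-2-en-1-one | CC(C)=CCC/C(C)=C/Cc1c(OCOC)cc(OC(C)OCC)c(C(=O)/C=C/c2ccc(OCOC)cc2)c1OCOC
F3 | step 13 | [6-(1-ethoxyethoxy)-3-geranyl-2,4-bis(methoxymethoxy)phenyl] {(2R,3S)-3-[4-(methoxymethoxy)phenyl]oxiran-2-yl} ketone | CC(C)=CCC/C(C)=C/Cc1c(OCOC)cc(OC(C)OCC)c(C(=O)[C@@H]2O[C@H]2c2ccc(OCOC)cc2)c1OCOC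
F4 | step 13 | [3-geranyl-6-hydroxy-2,4-bis(methoxymethoxy)phenyl] {(2R,3S)-3-[4-(methoxymethoxy)phenyl]oxiran-2-yl} ketone | CC(C)=CCC/C(C)=C/Cc1c(OCOC)cc(O)c(C(=O)[C@@H]2O[C@H]2c2ccc(OCOC)cc2)c1OCOC
F5 | step 13 | (2R,3R)-6-geranyl-3-hydroxy-5,7-bis(methoxymethoxy)-2-[4-(methoxymethoxy)phenyl]chroman-4-one | CC(C)=CCC/C(C)=C/Cc1c(OCOC)cc2c(c1OCOC)C(=O)[C@H](O)[C@@H](c1ccc(OCOC)cc1)O2
F6 | step 11 | 4-(methoxymethoxy)benzyl alcohol | COCOc1ccc(CO)cc1
F7 | step 11 | N-methoxy-2-{[4-(methoxymethoxy)benzyl]oxy}-N-methylacetamide | COCOc1ccc(COCC(=O)N(C)OC)cc1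
F8 | step 11 | 1-[6-(1-ethoxyethoxy)-3-geranyl-2,4-bis(methoxymethoxy)phenyl]-2-{[4-(methoxymethoxy)benzyl]oxy}ethan-1-one | CC(C)=CCC/C(C)=C/Cc1c(OCOC)cc(OC(C)OCC)c(C(=O)COCc2ccc(OCOC)cc2)c1OCOC
F9 | step 11 | 1-[3-geranyl-6-hydroxy-2,4-bis(methoxymethoxy)phenyl]-2-{[4-(methoxymethoxy)benzyl]oxy}ethan-1-one | CC(C)=CCC/C(C)=C/Cc1c(OCOC)cc(O)c(C(=O)COCc2ccc(OCOC)cc2)c1OCOC
F10 | step 3 | 2-[3,5-bis(methoxymethoxy)phenyl]-4,4,5,5-tetramethyl-1,3,2-dioxaborolane | COCOc1cc(B2OC(C)(C)C(C)(C)O2)cc(OCOC)c1
F11 | step 3 | 3,5-bis(methoxymethoxy)phenol | COCOc1cc(O)cc(OCOC)c1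
F12 | step 3 | [3,5-bis(methoxymethoxy)phenoxy]triisopropylsilane | COCOc1cc(O[Si](C(C)C)(C(C)C)C(C)C)cc(OCOC)c1
F13 | step 3 | [4-geranyl-3,5-bis(methoxymethoxy)phenoxy]triisopropylsilane | CC(C)=CCC/C(C)=C/Cc1c(OCOC)cc(O[Si](C(C)C)(C(C)C)C(C)C)cc1OCOC
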